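**Strategy.** Ring A is built last. Cutting C8–C8a and C4a–C5 leaves the complete ring B–ring C unit and a four-carbon chain. The key step uses two matched features. Read from C5 to C8 (OH, H, OH, OMe), ring A is an enolised, dehydrated 4-methoxy-3-oxobutanoate. The fusion bond C4a=C8a is the conjugated alkene of the ring C vinylogous ester: C8a accepts a nucleophile, and C4a then becomes nucleophilic. One operation joins a 1,4-dimethoxy-1,3-bis(silyloxy)butadiene to a monocyclic 4-pyranone, closes ring A, aromatises it and frees the 5,7-diol. The precursor is the 2-aryl-3-methoxy-4-pyranone that already carries the prenyl ether, with H at C6 and Br at C5. The bromine accounts for the two hydrogens that aromatisation must remove.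

Key step: step 8

Remark (stereochemistry): the target has no stereocentre, and its only non-aromatic alkene ends in two methyl groups. It is achiral, so no enantiomer has to be selected.

Remark (design): bromine is kept on pyranone C5. A leaving group on C6 would be expelled straight after the first bond forms, and the enol ether needed for the second bond would be lost. The fusion hydrogen C8a–H is not acidic, so a separate base stage for HBr loss is written into the key step.

Step 1
Reactants: 1 pyromeconic acid (3-hydroxy-4H-pyran-4-one)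
Product: 2 3-hydroxy-2-iodo-4H-pyran-4-one
Conditions: NIS (1.05 equiv), MeCN, 0 °C → rt, dark
Reagents that add atoms: N-iodosuccinimide, O=C1CCC(=O)N1I
Why: Electrophilic iodination of a 3-hydroxy-4-pyranone takes place at C2, ortho to the enolic OH, as in the halogenation of kojic acid and related hydroxypyranones.

Step 2
Reactants: 2 3-hydroxy-2-iodo-4H-pyran-4-one
Product: 3 2-iodo-3-methoxy-4H-pyran-4-one
Conditions: MeI (1.5 equiv), K2CO3 (1.5 equiv), acetone, rt
Reagents that add atoms: iodomethane, CI
Why: Williamson O-methylation of the acidic enol with a mild carbonate base leaves the β-iodo enone untouched.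

Step 3
Reactants: 3 2-iodo-3-methoxy-4H-pyran-4-one
Product: 4 5-bromo-2-iodo-3-methoxy-4H-pyran-4-one
Conditions: NBS (1.1 equiv), MeCN, rt → 45 °C, dark
Reagents that add atoms: N-bromosuccinimide, O=C1CCC(=O)N1Br
Why: Electrophilic α-halogenation of a 4-pyranone should occur at C5, the only free nucleophilic α-carbon of the vinylogous ester, because C6 is the electron-poor β-carbon and C2 and C3 are substituted.

Step 4
Reactants: 5 4-hydroxyphenylboronic acid pinacol ester; 6 prenyl bromide (1-bromo-3-methylbut-2-ene)
Product: 7 2-[4-(3-methylbut-2-enyloxy)phenyl]-4,4,5,5-tetramethyl-1,3,2-dioxaborolane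
Conditions: K2CO3 (1.5 equiv), dry acetone, 50 °C
Reagents that add atoms: none
Why: Williamson ether synthesis by SN2 attack of the phenoxide on the primary allylic bromide, under anhydrous carbonate conditions that the pinacol boronate tolerates.

Step 5
Reactants: 4 5-bromo-2-iodo-3-methoxy-4H-pyran-4-one; 7 2-[4-(3-methylbut-2-enyloxy)phenyl]-4,4,5,5-tetramethyl-1,3,2-dioxaborolane
Product: 8 5-bromo-3-methoxy-2-[4-(3-methylbut-2-enyloxy)phenyl]-4H-pyran-4-one
Conditions: 7 (1.0 equiv), Pd(dppf)Cl2 (3 mol %), K3PO4 (2 equiv), THF–H2O 10:1, 40 °C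
Reagents that add atoms: none
Why: In this site-selective Suzuki–Miyaura coupling, oxidative addition into the weak C–I bond at the electron-poor β-carbon C2 is much faster than into the α-C5–Br bond, so one equivalent of boronate at mild temperature should react at C2 only.

Step 6
Reactants: 9 methyl 4-methoxyacetoacetate
Product: 10 methyl 4-methoxy-3-(trimethylsilyloxy)but-2-enoate (E/Z mixture, geometry immaterial)
Conditions: TMSCl (1.5 equiv), Et3N (1.5 equiv), toluene, rt
Reagents that add atoms: chlorotrimethylsilane, C[Si](C)(C)Cl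
Why: Soft enolisation and O-silylation of a β-keto ester is the standard first stage in making a 1,3-bis(silyloxy)diene.

Step 7
Reactants: 10 methyl 4-methoxy-3-(trimethylsilyloxy)but-2-enoate
Product: 11 (3Z)-1,4-dimethoxy-1,3-bis(trimethylsilyloxy)buta-1,3-diene (ketene acetal geometry undefined)
Conditions: commercial LDA (1.3 equiv), THF, −78 °C; TMSCl (1.4 equiv), −78 °C → rt; hexane, filtration under argon, used crude
Reagents that add atoms: chlorotrimethylsilane, C[Si](C)(C)Cl
Why: γ-Deprotonation of the silyloxycrotonate gives the extended dienolate, and O-silylation at the ester oxygen gives the Chan-type diene, whose alkene geometry is erased on aromatisation.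

Step 8
Reactants: 8 5-bromo-3-methoxy-2-[4-(3-methylbut-2-enyloxy)phenyl]-4H-pyran-4-one; 11 (3Z)-1,4-dimethoxy-1,3-bis(trimethylsilyloxy)buta-1,3-diene
Product: 16 5,7-dihydroxy-3,8-dimethoxy-4'-prenyloxyflavone (target), via silyloxypyrylium triflate 12 (not isolated), via Michael adduct 13 (not isolated), via bromodione 14 (not isolated), via 7-O-silyl flavone 15 (not isolated)
Conditions: 11 (1.5 equiv), 2,6-di-tert-butylpyridine (0.3 equiv), CH2Cl2, −78 °C, TMSOTf (1.1 equiv), −78 → 0 °C; DBU (3.5 equiv), 0 °C → rt; MeOH, rt; pH 5 buffer work-up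
Reagents that add atoms: none
Why: Proposed new method: O-silylation of C4=O converts 8 into pyrylium salt 12, whose only unsubstituted position next to oxygen (pyranone C6, the future C8a) is attacked by the methoxy-bearing, most nucleophilic terminus of 11 in a vinylogous Mukaiyama–Michael addition (C8–C8a, adduct 13), and the silyl-activated ester-level carbon is then captured by the bromine-bearing silyl enol ether carbon (C4a–C5) with loss of TMSOMe, a 6-(enolexo)-exo-trig Claisen/Dieckmann closure of ring A that completes a stepwise polar [4+2] and gives 14. Because C8a–H of 14 is not α to a carbonyl, HBr cannot leave by the E1cB path open to haloquinone adducts, so DBU is added for an E2 dehydrobromination of the type that turns 3,3-dihalochromanones into 3-halochromones, and a cis H/Br fusion can epimerise at C8a by reversible oxa-Michael opening through the C8 enolate. The resulting trione tautomerises irreversibly to the aromatic ring A (15), and methanol removes the 7-O-silyl group. The closest known reaction types are the cyclohexene annulation of 4-silyloxybenzopyrylium salts with 2-silyloxydienes, the silyl-triflate-mediated addition of 1,3-bis(silyloxy)dienes to chromones, and the cycloaromatisation of ketene-acetal dienes with haloquinones. No stereocentre survives, since C8, C8a and C4a are only transiently tetrahedral and their configuration has no effect on the product. The step needs attack at C6 and not C2 with a head-to-tail diene orientation, which is secured by the aryl group blocking C2, by the polarisation of the diene towards its C4 terminus, and by a bromine that stays vinylic (so it cannot be displaced) until the ring is closed, while the hindered pyridine and low temperature shield the prenyl ether from acid.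

**Compound list**

1 | pyromeconic acid (3-hydroxy-4H-pyran-4-one) | O=c1ccocc1O | starting material
2 | 3-hydroxy-2-iodo-4H-pyran-4-one | O=c1ccoc(I)c1O | intermediate
3 | 2-iodo-3-methoxy-4H-pyran-4-one | COc1c(I)occc1=O | intermediate
4 | 5-bromo-2-iodo-3-methoxy-4H-pyran-4-one | COc1c(I)occ(Br)c1=O | intermediate
5 | 4-hydroxyphenylboronic acid pinacol ester | CC1(C)OB(c2ccc(O)cc2)OC1(C)C | starting material
6 | prenyl bromide (1-bromo-3-methylbut-2-ene) | CC(C)=CCBr | starting material
7 | 2-[4-(3-methylbut-2-enyloxy)phenyl]-4,4,5,5-tetramethyl-1,3,2-dioxaborolane | CC(C)=CCOc1ccc(cc1)B1OC(C)(C)C(C)(C)O1 | intermediate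
8 | 5-bromo-3-methoxy-2-[4-(3-methylbut-2-enyloxy)phenyl]-4H-pyran-4-one | COc1c(-c2ccc(OCC=C(C)C)cc2)occ(Br)c1=O | intermediate
9 | methyl 4-methoxyacetoacetate | COCC(=O)CC(=O)OC | starting material
10 | methyl 4-methoxy-3-(trimethylsilyloxy)but-2-enoate (E/Z mixture) | COCC(=CC(=O)OC)O[Si](C)(C)C | intermediate
11 | (3Z)-1,4-dimethoxy-1,3-bis(trimethylsilyloxy)buta-1,3-diene | CO/C=C(/C=C(OC)O[Si](C)(C)C)O[Si](C)(C)C | intermediate
12 | 5-bromo-3-methoxy-2-[4-(3-methylbut-2-enyloxy)phenyl]-4-(trimethylsilyloxy)pyrylium trifluoromethanesulfonate | COc1c(-c2ccc(OCC=C(C)C)cc2)[o+]cc(Br)c1O[Si](C)(C)C.[O-]S(=O)(=O)C(F)(F)F | intermediate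
13 | methyl 4-{3-bromo-5-methoxy-6-[4-(3-methylbut-2-enyloxy)phenyl]-4-(trimethylsilyloxy)-2H-pyran-2-yl}-4-methoxy-3-(trimethylsilyloxy)but-2-enoate (racemic diastereomer mixture, centres transient) | COC(=O)C=C(O[Si](C)(C)C)C(OC)C1OC(-c2ccc(OCC=C(C)C)cc2)=C(OC)C(O[Si](C)(C)C)=C1Br | intermediate
14 | 4a-bromo-3,8-dimethoxy-2-[4-(3-methylbut-2-enyloxy)phenyl]-7-(trimethylsilyloxy)-8,8a-dihydro-4aH-chromene-4,5-dione (racemic diastereomer mixture, centres transient) | COC1C(O[Si](C)(C)C)=CC(=O)C2(Br)C1OC(-c3ccc(OCC=C(C)C)cc3)=C(OC)C2=O | intermediate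
15 | 5-hydroxy-3,8-dimethoxy-2-[4-(3-methylbut-2-enyloxy)phenyl]-7-(trimethylsilyloxy)-4H-chromen-4-one | COc1c(-c2ccc(OCC=C(C)C)cc2)oc2c(OC)c(O[Si](C)(C)C)cc(O)c2c1=O | intermediate
16 | 5,7-dihydroxy-3,8-dimethoxy-4'-prenyloxyflavone | COc1c(-c2ccc(OCC=C(C)C)cc2)oc2c(OC)c(O)cc(O)c2c1=O | target

**Total step count:** 8. **Longest linear sequence:** 5 steps (1, 2, 3, 5, 8).

**Steps most likely to fail**

1. **Step 8.**
   - **Failure modes.** The cascade may stop after the first C–C bond, because a bromine-bearing silyl enol ether is a weak nucleophile and a donor-substituted ester is a weak electrophile. Once base arrives, ring C can open by retro-oxa-Michael reaction and re-close by aldol condensation at C4. The active methylene can also alkylate the bromine-bearing carbon. The prenyl ether may ionise at the cationic arylpyrylium stage.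
   - **Fallback.** It uses known chemistry, with ring A bought rather than built and ring B attached last. It sets out from 7 and comes back at 16. Hoesch acylation of commercial 2-methoxybenzene-1,3,5-triol with methoxyacetonitrile (ZnCl2, HCl, Et2O, 0 °C) should give the ketiminium chloride F1. Hot water hydrolyses this to 2-methoxy-1-(2,4,6-trihydroxy-3-methoxyphenyl)ethanone F2. One-carbon ring closure (BF3·OEt2, DMF, MsCl, 60 °C) should give 5,7-dihydroxy-3,8-dimethoxychromone F3. Closure is expected through the hydroxyl next to the methoxy group; the assignment is checked at this stage and any 6-methoxy isomer is removed. Silylation (TBSOTf, 2,6-lutidine, CH2Cl2) gives 5,7-bis(tert-butyldimethylsilyloxy)-3,8-dimethoxychromone F4. C2 zincation with TMPZnCl·LiCl in THF gives the chromon-2-ylzinc chloride F5, and iodine converts it into the 2-iodochromone F6. Suzuki coupling of F6 with 7 (Pd(PPh3)4, K2CO3, dioxane–H2O) gives the bis-silylated flavone F7. TBAF buffered with AcOH releases 16 without touching the prenyl ether.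

2. **Step 3.**
   - **Failure modes.** The brominating agent may attack ipso at the iodine-bearing C2 and cause halogen exchange. Substitution at C5 of the electron-poor ring may also be too slow.
   - **Fallback.** The order becomes arylation first and bromination afterwards. It sets out from 3 and comes back at 8. Suzuki coupling of 3 with 5 gives 2-(4-hydroxyphenyl)-3-methoxy-4H-pyran-4-one F8. Acetylation (Ac2O, pyridine) gives the aryl acetate F9, whose benzene ring is deactivated. Bromination (NBS, MeCN, or Br2 then Et3N) then has only pyranone C5 to attack, with no iodine present, and gives the 5-bromo acetate F10. Acid-catalysed methanolysis (catalytic AcCl, MeOH), which the pyranone tolerates, gives 5-bromo-2-(4-hydroxyphenyl)-3-methoxy-4H-pyran-4-one F11. Alkylation with 6 (K2CO3, acetone) gives 8.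

3. **Step 5.**
   - **Failure modes.** Site selectivity may erode through competing oxidative addition at C5–Br. Aqueous base may open the dihalopyranone hydrolytically. The boronate may protodeboronate.
   - **Fallback.** The coupling polarity is reversed and the reaction is base-free. It sets out from 4 and comes back at 8. Iodine–magnesium exchange, selective for C–I (iPrMgCl·LiCl, THF, −78 °C), gives (5-bromo-3-methoxy-4-oxo-4H-pyran-2-yl)magnesium chloride F12. ZnCl2 converts this into the corresponding zinc chloride F13. Negishi coupling (Pd(PPh3)4, THF, rt) with 1-iodo-4-(3-methylbut-2-enyloxy)benzene F14, made from 4-iodophenol and 6 (K2CO3, acetone), gives 8. Palladium now inserts into the aryl iodide, and only C2 carries a metal.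

**Further compounds**

F1 | step 8 | 2-methoxy-1-(2,4,6-trihydroxy-3-methoxyphenyl)ethaniminium chloride | COCC(=[NH2+])c1c(O)cc(O)c(OC)c1O.[Cl-]
F2 | step 8 | 2-methoxy-1-(2,4,6-trihydroxy-3-methoxyphenyl)ethanone | COCC(=O)c1c(O)cc(O)c(OC)c1O
F3 | step 8 | 5,7-dihydroxy-3,8-dimethoxy-4H-chromen-4-one | COc1coc2c(OC)c(O)cc(O)c2c1=O
F4 | step 8 | 5,7-bis(tert-butyldimethylsilyloxy)-3,8-dimethoxy-4H-chromen-4-one | COc1coc2c(OC)c(O[Si](C)(C)C(C)(C)C)cc(O[Si](C)(C)C(C)(C)C)c2c1=O
F5 | step 8 | [5,7-bis(tert-butyldimethylsilyloxy)-3,8-dimethoxy-4-oxo-4H-chromen-2-yl]zinc chloride | COc1c([Zn]Cl)oc2c(OC)c(O[Si](C)(C)C(C)(C)C)cc(O[Si](C)(C)C(C)(C)C)c2c1=O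
F6 | step 8 | 5,7-bis(tert-butyldimethylsilyloxy)-2-iodo-3,8-dimethoxy-4H-chromen-4-one | COc1c(I)oc2c(OC)c(O[Si](C)(C)C(C)(C)C)cc(O[Si](C)(C)C(C)(C)C)c2c1=O
F7 | step 8 | 5,7-bis(tert-butyldimethylsilyloxy)-3,8-dimethoxy-4'-prenyloxyflavone | COc1c(-c2ccc(OCC=C(C)C)cc2)oc2c(OC)c(O[Si](C)(C)C(C)(C)C)cc(O[Si](C)(C)C(C)(C)C)c2c1=O
F8 | step 3 | 2-(4-hydroxyphenyl)-3-methoxy-4H-pyran-4-one | COc1c(-c2ccc(O)cc2)occc1=O
F9 | step 3 | 4-(3-methoxy-4-oxo-4H-pyran-2-yl)phenyl acetate | COc1c(-c2ccc(OC(C)=O)cc2)occc1=O
F10 | step 3 | 4-(5-bromo-3-methoxy-4-oxo-4H-pyran-2-yl)phenyl acetate | COc1c(-c2ccc(OC(C)=O)cc2)occ(Br)c1=O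
F11 | step 3 | 5-bromo-2-(4-hydroxyphenyl)-3-methoxy-4H-pyran-4-one | COc1c(-c2ccc(O)cc2)occ(Br)c1=O
F12 | step 5 | (5-bromo-3-methoxy-4-oxo-4H-pyran-2-yl)magnesium chloride | COc1c([Mg]Cl)occ(Br)c1=O
F13 | step 5 | (5-bromo-3-methoxy-4-oxo-4H-pyran-2-yl)zinc chloride | COc1c([Zn]Cl)occ(Br)c1=O
F14 | step 5 | 1-iodo-4-(3-methylbut-2-enyloxy)benzene | CC(C)=CCOc1ccc(I)cc1
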